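The data were computed for substances that don't exist; scatter was added.

- The noon run reached 21.5% of its solid substrate at 4.00 d, and the midnight run reached 21.2%, although the midnight run held twice the reagent.

| flask | solid substrate | reagent | initiator | remark | time |
|---|---|---|---|---|---|
| noon | 0.26 M | 0.26 M | 13 mM | run made earlier |  |
| midnight | 0.26 M | 0.58 M | 13 mM | run made earlier |  |
| summer | 0.39 M | 0.39 M | 13 mM | run made earlier |  |
| flask | 0.26 M | 0.390 M | 13 mM |  | 4.0 d |

| run | time / d | product / % |
|---|---|---|
| noon | 0.333 | 0.9 |
| noon | 0.500 | 0.6 |
| noon | 0.833 | 3.8 |
| noon | 1.67 | 8.5 |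
| noon | 2.50 | 13.0 |
| noon | 4.00 | 21.5 |
| midnight | 0.625 | 3.5 |
| midnight | 1.25 | 6.3 |
| midnight | 2.08 | 10.7 |
| midnight | 2.50 | 12.9 |
| midnight | 3.00 | 15.9 |
| midnight | 4.00 | 21.2 |
| summer | 0.333 | 0.7 |
| summer | 1.04 | 3.5 |
| summer | 1.67 | 5.8 |
| summer | 3.00 | 11.2 |
| summer | 4.00 | 14.4 |

(scatter of a reading: 0.5 percentage points)

- solid, in amounts per volume of the solution: solid substrate
- at the start none of the solid substrate is in solution

- oak: doubling the solubility of the solid substrate, all else as stated
- cedar: doubling the amount of reagent, all else as stated
- elm: doubling the dissolution coefficient of the solid substrate, all else as stated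

* how much product there is at 4.0 d, in percent of the solid substrate charged
* the change that raises the amount of product at 4.0 d, in percent of the solid substrate charged most ("none" if none brings more than 2 percentage points) (oak / cedar / elm / none)
* amount of product at 4.0 d, in percent of the solid substrate charged, after elm

- The midnight run grows in a straight line: 10.7% at 2.08 d is half of its last reading, at half the time.
- So the rate v can be frozen. Noon and midnight average 13.9 mM d⁻¹ of product, a zero-order rate.
- For the flask, 21.3% is v times the time over c(solid substrate), the delivery number: the share of the charge that this rate turns into product by the reading.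
- The summer run played no part in v, so it tests the number: 14.2% reckoned, 14.4% read, with a scatter of 0.5 percentage points.
- This reckoning therefore expects about 21.3% in the flask and no gain from cedar. A doubled v gives 42.6%, this reckoning's figure for oak.
- One number stops short at elm: v does not show how far the solution stands from saturation.
- The forecast gives 21.4% (20.6% to 22.2%), with oak best and 40% after elm (31% to 43%), on the ground that “the supply of dissolved substrate limits the rate”.
- The flask gives 21.5%. Oak adds 21 points, cedar 0 points and elm 11 points, so oak comes first, and elm ends at 32.8%.

    initiator → 2 initiating radical (k = 9.94 × 10⁻⁷ s⁻¹)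
    starting material + initiating radical ⇌ chain carrier (K = 3.60 × 10⁵ L mol⁻¹, k = 5470 L mol⁻¹ s⁻¹)
    2 initiating radical → ended chains (k = 2.00 × 10⁸ L mol⁻¹ s⁻¹)
    reagent + chain carrier → product + initiating radical (k = 1460 L mol⁻¹ s⁻¹)
    solid substrate ⇌ starting material, rate k5*(cs5 - [starting material]) while solid is left; crystals form when [starting material] > cs5 (solubility = 13.0 mM, k = 1.94 × 10⁻⁵ s⁻¹)

- At 2.00 d the flask's starting material stood at 32.3% of saturation, and elm multiplied the product by 1.53. For the neighbour flask, the same charge read at 10 d, the delivery number gives 53.4%, and that flask holds 52.8%.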